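**Retrosynthetic overview**

1. The target is a trans-(2R,3S)-2,3-diarylchroman-4-one (ring A fused to pyranone ring C) with ring B on C2, ring D on C3 and an (E)-enone arm from ring D to ring E. The strategy rests on C2 being a benzylic ether carbon (bonded to O1 and ring B) and C3 lying between the C4 carbonyl and ring D. The C2–C3 bond is therefore cut to a keto carbene at C3 and a benzylic C–H of a ring A–O–CH2–ring B ether.
2. Ring C is the only ring made. It is closed by enantioselective dirhodium carbene C–H insertion of α-aryl α-diazo ketone 14 to give 16 (C2 from the catalyst, C3 by equilibration to trans).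
3. Diazo ketone 14 comes from deoxybenzoin 13 by diazo transfer. Ketone 13 comes from ring A/ring B aldehyde 6 (Mitsunobu ether) and ring D benzylic zinc reagent 11, followed by oxidation.
4. End game: Heck coupling of the ring D bromide with ring E aryl vinyl ketone 19, then acidic MOM cleavage, then buffered fluoride so that the ring D phenol is freed last.
5. Protecting groups: MOM on rings A, B and E. Ring D carries TIPS in place of a smaller silyl group, because TIPS resists DBU, amine and the acidic MOM cleavage and has no C–H next to oxygen.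

Key step: step 11

Assumption: Rh2(S-PTTL)4, dirhodium tetrakis[N-phthaloyl-(S)-tert-leucinate], is taken to direct the carbene to the pro-R benzylic hydrogen (giving 2R). If the first run shows the opposite sense, the mirror-image catalyst Rh2(R-PTTL)4 is used with nothing else changed.

**Route**

Step 1
Reactants: 1 4-hydroxybenzaldehyde
Product: 2 4-(methoxymethoxy)benzaldehyde
Conditions: MOMCl, i-Pr2NEt, CH2Cl2, 0 → 23 °C
Reagents that add atoms: chloromethyl methyl ether (MOMCl), COCCl
Why: O-alkylation of the phenol with the chloromethyl ether (Williamson-type acetal formation) masks the ring B oxygen as a MOM ether that is inert to hydride, Mitsunobu, organozinc, DBU and carbene conditions.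

Step 2
Reactants: 2 4-(methoxymethoxy)benzaldehyde
Product: 3 [4-(methoxymethoxy)phenyl]methanol
Conditions: NaBH4, MeOH, 0 °C
Reagents that add atoms: none
Why: Borohydride reduction of the aryl aldehyde should give the benzylic alcohol for the Mitsunobu step, the MOM acetal being inert to hydride.

Step 3
Reactants: 4 2,4-dihydroxybenzaldehyde
Product: 5 2-hydroxy-4-(methoxymethoxy)benzaldehyde
Conditions: MOMCl (1.05 equiv), K2CO3, acetone, 23 °C
Reagents that add atoms: chloromethyl methyl ether (MOMCl), COCCl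
Why: Regioselective phenol O-alkylation, because the 2-hydroxyl is held in a hydrogen bond to the formyl group and is less acidic, so one equivalent of MOMCl should alkylate only the 4-hydroxyl.

Step 4
Reactants: 5 2-hydroxy-4-(methoxymethoxy)benzaldehyde; 3 [4-(methoxymethoxy)phenyl]methanol
Product: 6 4-(methoxymethoxy)-2-{[4-(methoxymethoxy)benzyl]oxy}benzaldehyde
Conditions: PPh3, diisopropyl azodicarboxylate, THF, 0 → 23 °C
Reagents that add atoms: none
Why: Mitsunobu etherification joins the acidic salicylaldehyde phenol to the primary para-alkoxybenzyl alcohol under neutral conditions and so installs the O–CH2–ring B unit whose CH2 becomes C2, without handling a labile para-alkoxybenzyl halide.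

Step 5
Reactants: 7 5-bromo-2-hydroxybenzaldehyde
Product: 8 5-bromo-2-(triisopropylsilyloxy)benzaldehyde
Conditions: i-Pr3SiCl, imidazole, DMF, 23 °C
Reagents that add atoms: triisopropylsilyl chloride, CC(C)[Si](Cl)(C(C)C)C(C)C
Why: Imidazole-promoted silylation of the phenol gives an aryl TIPS ether that has no C–H next to oxygen, resists DBU and amine bases and outlasts the later acidic MOM cleavage.

Step 6
Reactants: 8 5-bromo-2-(triisopropylsilyloxy)benzaldehyde
Product: 9 [5-bromo-2-(triisopropylsilyloxy)phenyl]methanol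
Conditions: NaBH4, MeOH/THF, 0 °C, prompt NH4Cl quench
Reagents that add atoms: none
Why: Borohydride reduction of the aldehyde should be clean, the bulky TIPS group and the short, cold reaction suppressing phenol-to-alkoxide silyl migration.

Step 7
Reactants: 9 [5-bromo-2-(triisopropylsilyloxy)phenyl]methanol
Product: 10 [4-bromo-2-(chloromethyl)phenoxy]triisopropylsilane
Conditions: PPh3, N-chlorosuccinimide, CH2Cl2, 0 → 23 °C
Reagents that add atoms: N-chlorosuccinimide, O=C1CCC(=O)N1Cl
Why: Appel-type chlorination converts the benzylic alcohol into the chloride under neutral conditions that spare the silyl ether and the aryl bromide.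

Step 8
Reactants: 10 [4-bromo-2-(chloromethyl)phenoxy]triisopropylsilane; 6 4-(methoxymethoxy)-2-{[4-(methoxymethoxy)benzyl]oxy}benzaldehyde
Product: 12 racemic 2-[5-bromo-2-(triisopropylsilyloxy)phenyl]-1-[4-(methoxymethoxy)-2-{[4-(methoxymethoxy)benzyl]oxy}phenyl]ethan-1-ol, via benzylzinc chloride 11 (not isolated)
Conditions: Zn dust (activated with cat. BrCH2CH2Br and Me3SiCl), LiCl, THF, 25 °C; then 6, MgCl2, THF, 0 → 25 °C; aq. NH4Cl
Reagents that add atoms: none
Why: LiCl-promoted zinc insertion is selective for the benzylic C–Cl bond over the aryl C–Br bond, and the benzylic zinc chloride should add to the aldehyde (MgCl2-accelerated 1,2-addition) without touching acetals or silyl ether, the racemic carbinol centre being removed in step 9.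

Step 9
Reactants: 12 racemic 2-[5-bromo-2-(triisopropylsilyloxy)phenyl]-1-[4-(methoxymethoxy)-2-{[4-(methoxymethoxy)benzyl]oxy}phenyl]ethan-1-ol
Product: 13 2-[5-bromo-2-(triisopropylsilyloxy)phenyl]-1-[4-(methoxymethoxy)-2-{[4-(methoxymethoxy)benzyl]oxy}phenyl]ethan-1-one
Conditions: Dess–Martin periodinane, NaHCO3, CH2Cl2, 0 → 23 °C
Reagents that add atoms: none
Why: Dess–Martin oxidation of the secondary benzylic alcohol under buffered, non-acidic conditions should give the deoxybenzoin without harming the MOM groups or the para-alkoxybenzyl ether.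

Step 10
Reactants: 13 2-[5-bromo-2-(triisopropylsilyloxy)phenyl]-1-[4-(methoxymethoxy)-2-{[4-(methoxymethoxy)benzyl]oxy}phenyl]ethan-1-one
Product: 14 2-diazo-2-[5-bromo-2-(triisopropylsilyloxy)phenyl]-1-[4-(methoxymethoxy)-2-{[4-(methoxymethoxy)benzyl]oxy}phenyl]ethan-1-one
Conditions: 4-acetamidobenzenesulfonyl azide, DBU, MeCN, 0 → 23 °C
Reagents that add atoms: 4-acetamidobenzenesulfonyl azide, CC(=O)Nc1ccc(cc1)S(=O)(=O)N=[N+]=[N-]
Why: Regitz diazo transfer, in which DBU deprotonates the doubly activated ArC(O)–CH2–Ar methylene and the enolate takes N2 from the sulfonyl azide, the only enolisable position being the one required.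

Step 11
Reactants: 14 2-diazo-2-[5-bromo-2-(triisopropylsilyloxy)phenyl]-1-[4-(methoxymethoxy)-2-{[4-(methoxymethoxy)benzyl]oxy}phenyl]ethan-1-one
Product: 16 trans-(2R,3S)-3-[5-bromo-2-(triisopropylsilyloxy)phenyl]-7-(methoxymethoxy)-2-[4-(methoxymethoxy)phenyl]chroman-4-one, via cis-(2R,3R)-chromanone 15 (not isolated)
Conditions: Rh2(S-PTTL)4 (1 mol %), 4 Å MS, toluene, −20 → 23 °C, slow addition of 14; then Et3N (0.2 equiv), 23 °C
Reagents that add atoms: none
Why: Rh2(S-PTTL)4 expels N2 from 14 to give a donor–acceptor dirhodium carbene at the future C3, which takes one benzylic hydrogen of the ArO–CH2–ring B group through a three-centre, hydride-transfer-like transition state and forms the C2–C3 bond with retention at that carbon. The closest known reaction type is the chiral dirhodium carboxylate-catalysed intramolecular C–H insertion of ortho-alkoxyaryl α-diazo ketones next to the ether oxygen, which gives 2,3-disubstituted chroman-4-ones, and the same catalyst family is established for cyclisations of α-aryl α-diazo ketones. Ring C closes by 1,6-insertion through a six-membered transition state, the carbene carbon C3 bonding to C2 at the far end of the chain C4, C4a, C8a, O1. C2 is set by the catalyst, whose chiral carboxylate pocket has to deliver the carbene to the pro-R hydrogen (2R), while C3 is first formed kinetically (cis isomer 15 expected) and is then equilibrated by catalytic Et3N through the enol to the diequatorial trans arrangement, so that 3S follows from 2R under thermodynamic control. The step needs C–H insertion to win over oxonium ylide formation at O1 followed by 1,2-benzyl shift, over Wolff rearrangement and over attack at other C–H bonds. The substrate secures this because the ether oxygen is a weakly basic vinylogous ester oxygen, the target C–H is activated both by that oxygen and by the para-oxygenated ring B, the aryl donor tempers the carbene, and the ring D oxygen carries a silyl group with no C–H next to oxygen within reach.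

Step 12
Reactants: 4 2,4-dihydroxybenzaldehyde
Product: 17 2,4-bis(methoxymethoxy)benzaldehyde
Conditions: MOMCl (3 equiv), i-Pr2NEt, CH2Cl2, 0 → 40 °C
Reagents that add atoms: chloromethyl methyl ether (MOMCl), COCCl
Why: Exhaustive phenol O-alkylation with excess MOMCl and amine base should protect both hydroxyls, including the hydrogen-bonded ortho one, so that the later vinyl ketone cannot close to a chromanone.

Step 13
Reactants: 17 2,4-bis(methoxymethoxy)benzaldehyde
Product: 18 racemic 1-[2,4-bis(methoxymethoxy)phenyl]prop-2-en-1-ol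
Conditions: CH2=CHMgBr, THF, −78 → 0 °C; aq. NH4Cl
Reagents that add atoms: vinylmagnesium bromide, C=C[Mg]Br
Why: Grignard 1,2-addition of the vinyl nucleophile to the aryl aldehyde gives the allylic alcohol, whose stereocentre is removed in step 14.

Step 14
Reactants: 18 racemic 1-[2,4-bis(methoxymethoxy)phenyl]prop-2-en-1-ol
Product: 19 1-[2,4-bis(methoxymethoxy)phenyl]prop-2-en-1-one
Conditions: MnO2 (activated, excess), CH2Cl2, 23 °C; used at once as a solution
Reagents that add atoms: none
Why: Manganese dioxide oxidation of the doubly activated benzylic and allylic alcohol is neutral and heterogeneous, which suits the polymerisation-prone aryl vinyl ketone.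

Step 15
Reactants: 16 trans-(2R,3S)-3-[5-bromo-2-(triisopropylsilyloxy)phenyl]-7-(methoxymethoxy)-2-[4-(methoxymethoxy)phenyl]chroman-4-one; 19 1-[2,4-bis(methoxymethoxy)phenyl]prop-2-en-1-one
Product: 20 (2R,3S)-3-{5-[(E)-3-[2,4-bis(methoxymethoxy)phenyl]-3-oxoprop-1-en-1-yl]-2-(triisopropylsilyloxy)phenyl}-7-(methoxymethoxy)-2-[4-(methoxymethoxy)phenyl]chroman-4-one
Conditions: Pd2(dba)3 (2.5 mol %), [(t-Bu)3PH]BF4 (6 mol %), Cy2NMe (1.2 equiv), 19 (2 equiv), 1,4-dioxane, 25–40 °C
Reagents that add atoms: none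
Why: Mizoroki–Heck coupling in which the bulky electron-rich phosphine lets zerovalent palladium insert into the electron-rich aryl bromide near room temperature, syn carbopalladation of the vinyl ketone and syn β-hydride elimination give the (E)-enone, and the hindered amine only takes up HBr, which keeps base stress on C2 and C3 low.

Step 16
Reactants: 20 (2R,3S)-3-{5-[(E)-3-[2,4-bis(methoxymethoxy)phenyl]-3-oxoprop-1-en-1-yl]-2-(triisopropylsilyloxy)phenyl}-7-(methoxymethoxy)-2-[4-(methoxymethoxy)phenyl]chroman-4-one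
Product: 21 (2R,3S)-3-{5-[(E)-3-(2,4-dihydroxyphenyl)-3-oxoprop-1-en-1-yl]-2-(triisopropylsilyloxy)phenyl}-7-hydroxy-2-(4-hydroxyphenyl)chroman-4-one
Conditions: aq. HCl (to ca. 1.5 M), MeOH/THF, 23–35 °C
Reagents that add atoms: none
Why: Acid-catalysed acetal exchange with methanol removes the four MOM groups while the acid-stable aryl TIPS ether keeps the ring D phenol masked, so that this phenol cannot cyclise and dehydrate onto the C4 ketone under acid, and the same acid holds C3 at its trans equilibrium by enolisation.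

Step 17
Reactants: 21 (2R,3S)-3-{5-[(E)-3-(2,4-dihydroxyphenyl)-3-oxoprop-1-en-1-yl]-2-(triisopropylsilyloxy)phenyl}-7-hydroxy-2-(4-hydroxyphenyl)chroman-4-one
Product: 22 (2R,3S)-3-{5-[(E)-3-(2,4-dihydroxyphenyl)-3-oxoprop-1-en-1-yl]-2-hydroxyphenyl}-7-hydroxy-2-(4-hydroxyphenyl)chroman-4-one (CNP0183323.3)
Conditions: TBAF, AcOH (1:1), THF, 0 → 23 °C
Reagents that add atoms: none
Why: Fluoride-mediated desilylation frees the ring D phenol last, with acetic acid buffering so that no phenoxide is present to trigger retro-oxa-Michael opening at C2 or closure of the chalcone.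

**Compound list**

1 | 4-hydroxybenzaldehyde | O=Cc1ccc(O)cc1 | starting material
2 | 4-(methoxymethoxy)benzaldehyde | COCOc1ccc(C=O)cc1 | intermediate
3 | [4-(methoxymethoxy)phenyl]methanol | COCOc1ccc(CO)cc1 | intermediate
4 | 2,4-dihydroxybenzaldehyde | O=Cc1ccc(O)cc1O | starting material
5 | 2-hydroxy-4-(methoxymethoxy)benzaldehyde | COCOc1ccc(C=O)c(O)c1 | intermediate
6 | 4-(methoxymethoxy)-2-{[4-(methoxymethoxy)benzyl]oxy}benzaldehyde | COCOc1ccc(COc2cc(OCOC)ccc2C=O)cc1 | intermediate
7 | 5-bromo-2-hydroxybenzaldehyde | O=Cc1cc(Br)ccc1O | starting material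
8 | 5-bromo-2-(triisopropylsilyloxy)benzaldehyde | CC(C)[Si](Oc1ccc(Br)cc1C=O)(C(C)C)C(C)C | intermediate
9 | [5-bromo-2-(triisopropylsilyloxy)phenyl]methanol | CC(C)[Si](Oc1ccc(Br)cc1CO)(C(C)C)C(C)C | intermediate
10 | [4-bromo-2-(chloromethyl)phenoxy]triisopropylsilane | CC(C)[Si](Oc1ccc(Br)cc1CCl)(C(C)C)C(C)C | intermediate
11 | [5-bromo-2-(triisopropylsilyloxy)benzyl]zinc chloride | CC(C)[Si](Oc1ccc(Br)cc1C[Zn]Cl)(C(C)C)C(C)C | intermediate
12 | racemic 2-[5-bromo-2-(triisopropylsilyloxy)phenyl]-1-[4-(methoxymethoxy)-2-{[4-(methoxymethoxy)benzyl]oxy}phenyl]ethan-1-ol | COCOc1ccc(COc2cc(OCOC)ccc2C(O)Cc3cc(Br)ccc3O[Si](C(C)C)(C(C)C)C(C)C)cc1 | intermediate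
13 | 2-[5-bromo-2-(triisopropylsilyloxy)phenyl]-1-[4-(methoxymethoxy)-2-{[4-(methoxymethoxy)benzyl]oxy}phenyl]ethan-1-one | COCOc1ccc(COc2cc(OCOC)ccc2C(=O)Cc3cc(Br)ccc3O[Si](C(C)C)(C(C)C)C(C)C)cc1 | intermediate
14 | 2-diazo-2-[5-bromo-2-(triisopropylsilyloxy)phenyl]-1-[4-(methoxymethoxy)-2-{[4-(methoxymethoxy)benzyl]oxy}phenyl]ethan-1-one | COCOc1ccc(COc2cc(OCOC)ccc2C(=O)C(=[N+]=[N-])c3cc(Br)ccc3O[Si](C(C)C)(C(C)C)C(C)C)cc1 | intermediate
15 | cis-(2R,3R)-3-[5-bromo-2-(triisopropylsilyloxy)phenyl]-7-(methoxymethoxy)-2-[4-(methoxymethoxy)phenyl]chroman-4-one | CC(C)[Si](Oc1ccc(Br)cc1[C@H]2C(=O)c3ccc(OCOC)cc3O[C@H]2c4ccc(OCOC)cc4)(C(C)C)C(C)C | intermediate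
16 | trans-(2R,3S)-3-[5-bromo-2-(triisopropylsilyloxy)phenyl]-7-(methoxymethoxy)-2-[4-(methoxymethoxy)phenyl]chroman-4-one | CC(C)[Si](Oc1ccc(Br)cc1[C@@H]2C(=O)c3ccc(OCOC)cc3O[C@H]2c4ccc(OCOC)cc4)(C(C)C)C(C)C | intermediate
17 | 2,4-bis(methoxymethoxy)benzaldehyde | COCOc1ccc(C=O)c(OCOC)c1 | intermediate
18 | racemic 1-[2,4-bis(methoxymethoxy)phenyl]prop-2-en-1-ol | COCOc1ccc(C(O)C=C)c(OCOC)c1 | intermediate
19 | 1-[2,4-bis(methoxymethoxy)phenyl]prop-2-en-1-one | COCOc1ccc(C(=O)C=C)c(OCOC)c1 | intermediate
20 | (2R,3S)-3-{5-[(E)-3-[2,4-bis(methoxymethoxy)phenyl]-3-oxoprop-1-en-1-yl]-2-(triisopropylsilyloxy)phenyl}-7-(methoxymethoxy)-2-[4-(methoxymethoxy)phenyl]chroman-4-one | CC(C)[Si](Oc1ccc(/C=C/C(=O)c5ccc(OCOC)cc5OCOC)cc1[C@@H]2C(=O)c3ccc(OCOC)cc3O[C@H]2c4ccc(OCOC)cc4)(C(C)C)C(C)C | intermediate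
21 | (2R,3S)-3-{5-[(E)-3-(2,4-dihydroxyphenyl)-3-oxoprop-1-en-1-yl]-2-(triisopropylsilyloxy)phenyl}-7-hydroxy-2-(4-hydroxyphenyl)chroman-4-one | CC(C)[Si](Oc1ccc(/C=C/C(=O)c5ccc(O)cc5O)cc1[C@@H]2C(=O)c3ccc(O)cc3O[C@H]2c4ccc(O)cc4)(C(C)C)C(C)C | intermediate
22 | (2R,3S)-3-{5-[(E)-3-(2,4-dihydroxyphenyl)-3-oxoprop-1-en-1-yl]-2-hydroxyphenyl}-7-hydroxy-2-(4-hydroxyphenyl)chroman-4-one | O=C(/C=C/c1ccc(O)c([C@@H]2C(=O)c3ccc(O)cc3O[C@H]2c2ccc(O)cc2)c1)c1ccc(O)cc1O | target

**Step count**

Total: 17 steps. Longest linear sequence: 10 steps (steps 5, 6, 7, 8, 9, 10, 11, 15, 16, 17; the ring B line through steps 1, 2, 4 is equally long).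

**Steps most likely to fail**

Step 11 (carbene C–H insertion). The carbene may be captured by the ether oxygen O1, giving an oxonium ylide that undergoes 1,2-benzyl shift to a benzofuranone; Wolff rearrangement may compete; or the catalyst may discriminate poorly between the two benzylic hydrogens, giving low enantiomeric purity at C2. The fallback sets out from ketone 13 and comes back at 16. Oxidative cleavage of the para-alkoxybenzyl ether of 13 with DDQ in wet CH2Cl2 should give 2-[5-bromo-2-(triisopropylsilyloxy)phenyl]-1-[2-hydroxy-4-(methoxymethoxy)phenyl]ethan-1-one F1 and return aldehyde 2. Pyrrolidine-catalysed condensation of F1 with 2 in ethanol at 60 °C (Knoevenagel-type condensation followed by oxa-Michael ring closure, the classical construction of 2,3-diarylchroman-4-ones) should give racemic trans-3-[5-bromo-2-(triisopropylsilyloxy)phenyl]-7-(methoxymethoxy)-2-[4-(methoxymethoxy)phenyl]chroman-4-one F2. Preparative HPLC on a chiral stationary phase then delivers the (2R,3S) enantiomer 16.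

Step 15 (Heck coupling). The aryl vinyl ketone may oligomerise in the presence of amine and phosphine, and prolonged contact with amine may erode the C2 configuration through enolisation at C3 and reversible retro-oxa-Michael ring opening. The fallback sets out from bromide 16 and comes back at 20, forming the enone C=C bond by metathesis without any base. Stille coupling of 16 with tributyl(vinyl)stannane and Pd(PPh3)4 in toluene at 90 °C should give trans-(2R,3S)-7-(methoxymethoxy)-2-[4-(methoxymethoxy)phenyl]-3-[2-(triisopropylsilyloxy)-5-vinylphenyl]chroman-4-one F3. Olefin cross-metathesis of F3 with excess vinyl ketone 19, using the second-generation Hoveyda–Grubbs catalyst RuCl2(H2IMes)(=CH-C6H4-2-O-i-Pr) in CH2Cl2 at 40 °C, should give the (E)-enone 20 with loss of ethene.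

Step 16 (acidic MOM cleavage). Once the ring E ortho phenol is freed, acid may promote its oxa-Michael closure onto the enone (chalcone-to-flavanone isomerisation). The fallback sets out from 4 and 16 and comes back at target 22; it keeps the ring E oxygens silylated while acid is present. Silylation of 4 with i-Pr3SiOTf and 2,6-lutidine in CH2Cl2 should give 2,4-bis(triisopropylsilyloxy)benzaldehyde F4. Addition of CH2=CHMgBr gives racemic 1-[2,4-bis(triisopropylsilyloxy)phenyl]prop-2-en-1-ol F5, and MnO2 oxidation gives 1-[2,4-bis(triisopropylsilyloxy)phenyl]prop-2-en-1-one F6. Heck coupling of F6 with 16 under the conditions of step 15 should give (2R,3S)-3-{5-[(E)-3-[2,4-bis(triisopropylsilyloxy)phenyl]-3-oxoprop-1-en-1-yl]-2-(triisopropylsilyloxy)phenyl}-7-(methoxymethoxy)-2-[4-(methoxymethoxy)phenyl]chroman-4-one F7. HCl in MeOH/THF then removes only the two MOM groups of rings A and B, giving (2R,3S)-3-{5-[(E)-3-[2,4-bis(triisopropylsilyloxy)phenyl]-3-oxoprop-1-en-1-yl]-2-(triisopropylsilyloxy)phenyl}-7-hydroxy-2-(4-hydroxyphenyl)chroman-4-one F8, in which the silylated ring E oxygen cannot add to the enone. TBAF buffered with AcOH removes the three silyl groups to give 22.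

**Further compounds**

F1 | step 11 | 2-[5-bromo-2-(triisopropylsilyloxy)phenyl]-1-[2-hydroxy-4-(methoxymethoxy)phenyl]ethan-1-one | COCOc1ccc(C(=O)Cc2cc(Br)ccc2O[Si](C(C)C)(C(C)C)C(C)C)c(O)c1
F2 | step 11 | racemic trans-3-[5-bromo-2-(triisopropylsilyloxy)phenyl]-7-(methoxymethoxy)-2-[4-(methoxymethoxy)phenyl]chroman-4-one | CC(C)[Si](Oc1ccc(Br)cc1[C@@H]2C(=O)c3ccc(OCOC)cc3O[C@H]2c4ccc(OCOC)cc4)(C(C)C)C(C)C.CC(C)[Si](Oc1ccc(Br)cc1[C@H]2C(=O)c3ccc(OCOC)cc3O[C@@H]2c4ccc(OCOC)cc4)(C(C)C)C(C)C
F3 | step 15 | trans-(2R,3S)-7-(methoxymethoxy)-2-[4-(methoxymethoxy)phenyl]-3-[2-(triisopropylsilyloxy)-5-vinylphenyl]chroman-4-one | CC(C)[Si](Oc1ccc(C=C)cc1[C@@H]2C(=O)c3ccc(OCOC)cc3O[C@H]2c4ccc(OCOC)cc4)(C(C)C)C(C)C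
F4 | step 16 | 2,4-bis(triisopropylsilyloxy)benzaldehyde | CC(C)[Si](Oc1ccc(C=O)c(O[Si](C(C)C)(C(C)C)C(C)C)c1)(C(C)C)C(C)C
F5 | step 16 | racemic 1-[2,4-bis(triisopropylsilyloxy)phenyl]prop-2-en-1-ol | CC(C)[Si](Oc1ccc(C(O)C=C)c(O[Si](C(C)C)(C(C)C)C(C)C)c1)(C(C)C)C(C)C
F6 | step 16 | 1-[2,4-bis(triisopropylsilyloxy)phenyl]prop-2-en-1-one | CC(C)[Si](Oc1ccc(C(=O)C=C)c(O[Si](C(C)C)(C(C)C)C(C)C)c1)(C(C)C)C(C)C
F7 | step 16 | (2R,3S)-3-{5-[(E)-3-[2,4-bis(triisopropylsilyloxy)phenyl]-3-oxoprop-1-en-1-yl]-2-(triisopropylsilyloxy)phenyl}-7-(methoxymethoxy)-2-[4-(methoxymethoxy)phenyl]chroman-4-one | CC(C)[Si](Oc1ccc(/C=C/C(=O)c5ccc(O[Si](C(C)C)(C(C)C)C(C)C)cc5O[Si](C(C)C)(C(C)C)C(C)C)cc1[C@@H]2C(=O)c3ccc(OCOC)cc3O[C@H]2c4ccc(OCOC)cc4)(C(C)C)C(C)C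
F8 | step 16 | (2R,3S)-3-{5-[(E)-3-[2,4-bis(triisopropylsilyloxy)phenyl]-3-oxoprop-1-en-1-yl]-2-(triisopropylsilyloxy)phenyl}-7-hydroxy-2-(4-hydroxyphenyl)chroman-4-one | CC(C)[Si](Oc1ccc(/C=C/C(=O)c5ccc(O[Si](C(C)C)(C(C)C)C(C)C)cc5O[Si](C(C)C)(C(C)C)C(C)C)cc1[C@@H]2C(=O)c3ccc(O)cc3O[C@H]2c4ccc(O)cc4)(C(C)C)C(C)C
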